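The data were generated by integration with constants of no real substance, and the scatter is random.

If product B follows the ratio of the charges and not their strength, the new flask can be reckoned from the earlier runs; that was the question put to the meeting.

| flask | first end groups | second end groups | remark | time |
|---|---|---|---|---|
| midnight | 0.20 M | 0.90 equiv | run made earlier |  |
| spring | 0.30 M | 0.90 equiv | run made earlier |  |
| summer | 0.40 M | 1.4 equiv | run made earlier |  |
| flask | 0.40 M | 0.900 equiv |  | 3.0 d |

| run | time / d | first end groups / % | over-reaction product B / % | links / % |
|---|---|---|---|---|
| midnight | 0.417 | 0 | 55 | 0 |
| midnight | 0.833 | 0 | 55 | 0 |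
| midnight | 1.25 | 1 | 55 | 0 |
| midnight | 1.67 | 0 | 57 | 0 |
| midnight | 2.00 | 1 | 54 | 0 |
| midnight | 2.50 | 1 | 57 | 1 |
| midnight | 3.00 | 0 | 57 | 1 |
| spring | 0.167 | 1 | 54 | 5 |
| spring | 0.500 | 0 | 55 | 1 |
| spring | 0.833 | 0 | 53 | 1 |
| spring | 1.25 | 0 | 55 | 3 |
| spring | 1.67 | 2 | 57 | 0 |
| spring | 2.50 | 3 | 55 | 0 |
| spring | 3.00 | 0 | 54 | 0 |
| summer | 0.250 | 2 | 66 | 0 |
| summer | 0.833 | 0 | 66 | 0 |
| summer | 1.25 | 0 | 67 | 1 |
| summer | 2.00 | 1 | 68 | 0 |
| summer | 3.00 | 0 | 66 | 0 |

(each reading ± 1.5 percentage points)

- the reaction counts as stopped when no species that holds the first end groups changes by six tenths of a point or more over the second half of the time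

- why nothing more happens at 3.0 d, or that something still does (forward and back rates have come level / all of the first end groups has reacted / the second end groups has run out first / it is still moving)
- share of the first end groups used up at 3.0 d
- over-reaction product B at 3.0 d, in percent of the first end groups charged

The analyst reported that the highest reading of first end groups, 3% in spring, lay at two scatters from zero, so she expected 100% used in the new flask at 3.0 d. She added that midnight and spring, at one ratio and different strengths, averaged 55.7% and 54.7% of product B, which the scatter cannot part, while midnight's readings of first end groups and links stand at 1% or below, against a gap of 44.3% between its product B and the full charge.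

The kineticist therefore argued for a second way out that responds to strength as the first does, and he solved both ends. Let x be the second end groups as a fraction of the first charge. At small x the product should equal x, and at large x the whole charge. Taking the selectivity factor between the two ways as one, he joined the ends as x(1 − exp(−1/x)), which gives 71.5% for summer and 60.4% for the flask.

Summer averaged 66.6%, so the keep, the share of the curve's product read as product B, is 93.2%. The meeting's figure for the flask was therefore 56.3%.

The forecast said that all of the first end groups has reacted, with 100% used and 55% of product B, holding that “concentration barely matters”; its figure for product B lies 1.3 percentage points under the meeting's.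

The flask gives 55.2% of product B at 3.0 d, with 100% used: all of the first end groups has reacted.

    links → over-reaction product B (k = 2.00 × 10⁻⁴ /s)
    first end groups + second end groups ⇌ links + released group (K = 18.0, k = 0.0100 /M/s)
    links → over-reaction product A (k = 7.50 × 10⁻⁶ /s)
    2 first end groups → homo dimer (k = 0.00510 /M/s)

Moved alone, the second end groups shift the flask's product B by 5 points at 0.757 equiv or 1.08 equiv. The flask's own keep comes to 91.4%. A neighbour flask charged with 0.230 equiv of second end groups has a curve value of 22.7%, which summer's keep turns into 21.2%, and that neighbour holds 20.6% of product B.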